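- The time of reading, 3.0 min, is what I count against. Your hunch that the flask at 0.12 M has come to rest by then can be tested in half-lives.

| flask | substrate | remark | time |
|---|---|---|---|
| south-west | 0.060 M | run made earlier |  |
| east | 0.090 M | run made earlier |  |
| flask | 0.12 M |  | 3.0 min |

- south-west (time / min: substrate / %, target / %): 0.250: 18.3, 24.4; 0.833: 11.2, 12.1; 1.33: 10.8, 10.6; 2.00: 11.5, 10.4; 3.00: 10.7, 10.6
- east (time / min: substrate / %, target / %): 0.667: 12.3, 13.1; 1.33: 10.1, 11.3; 2.00: 10.2, 11.1; 2.50: 9.2, 10.1; 3.00: 10.0, 10.8

(readings scatter by 0.5 percentage points)

- the earlier runs were read with a standard deviation of 0.5 percentage points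
- the reaction counts as stopped when no species that holds the substrate changes by six tenths of a point or more over the second half of the time
- what has gone from substrate into another species counts as reacted, even if it can come back

1. which holds at 3.0 min: what has brought the reaction to rest, or that it has not come to rest (forward and back rates have come level / it is still moving / all of the substrate has reacted)
2. how much of the substrate has reacted by 3.0 min
3. how much target there is at 3.0 min, in percent of the substrate charged
4. how much isomer of the product there is at 3.0 min, in percent of the substrate charged

- In the south-west run the target overshoots and falls back: its excess over the last reading shrinks from 14 percentage points at 0.250 min to 1.5 points at 0.833 min.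
- Taken as exponential, that gives 0.182 min as the time in which the excess halves, my approach half-life (a relaxation half-life). It is a reading and carries the scatter.
- Carried to the east run at 0.090 M, it predicts an excess of 2.8 points at 0.667 min. The east run reads 2.3 points, about one scatter of 0.5 points away, so I see no shift with the charge.
- If it holds at 0.12 M too, 3.0 min is 16.5 half-lives, so I expect this flask to be at rest, and the count ends there: it says when, not how much.
- For the amounts I use the forecast: forward and back rates have come level, 90 % reacted (88.5 % to 91.5 %), 10.7 % target (9.7 % to 11.7 %), 79.3 % isomer (77.5 % to 81 %). Its ground: “The plateau barely depends on concentration”.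
- In the flask forward and back rates have come level, with 89.9 % reacted, 10.4 % target and 76.5 % isomer, so the forecast stands within tolerance. The flask also holds 3.03 % dormant form, and its isomer lies 2.8 points under the forecast, which is below the forecast's own low end of 77.5 %. To put the target 5 points off, the reading has to come as early as 0.504 min, which is 2.77 approach half-lives.

    substrate ⇌ target (K = 1.03, k = 0.223 s⁻¹)
    substrate ⇌ isomer of the product (K = 7.60, k = 0.125 s⁻¹)
    substrate ⇌ dormant form (K = 0.301, k = 0.0773 s⁻¹)

- Read at 8.0 min, the same flask stands 44.0 approach half-lives from the start, so the count expects no change. It gives 89.9 % reacted, 10.4 % target and 76.5 % isomer.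

(The numbers in the tables were computed from invented constants; the scatter is artificial.)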